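**Retrosynthetic overview**

1. The target is (13R)-8β,17:9α,13-diepoxylabdane-19,6β:16,15-diolide. The last disconnection is C3–C4 of ring A, which leads to the 3,4-seco diene 31 (C10 allyl arm C1–C3 plus exocyclic C4=C18 on the 19,6β-lactone). Ring A is closed by a hydrogen-atom-transfer-initiated 6-endo radical cyclisation that also creates the C18 methyl group and the quaternary C4.
2. Enabling feature: C4 is the α-carbon of the lactone ring C19–O–C6–C5–C4, so C4/C18 can be stored as an α-methylene lactone. The cis-fused lactone and the trans-diequatorial C5 and C10 arms on ring B hold the C4 radical and C3 in a chair array and leave only one configuration open at C4.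
3. Compound 31 comes from ring B carrying every heterocycle: the 19,6β-lactone (oxidative lactonisation after inversion of C6 through the ketone), the 8β,17-oxirane (trans-diaxial bromohydrin of the C7=C8 alkene, then diol to epoxide), the spiro-tetrahydrofuran (acid-induced dienyl cation closure at C9) and the butyrolactone (translactonisation).
4. Carbon sources: ring B with C4, C17, C18, C19 from (R)-carvone; C20 from MeI; C1–C3 from allyl bromide; C11–C12 from vinylmagnesium bromide; C13–C16 from (R)-malic acid, whose pivalaldehyde acetal sets C13.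
5. Ring order: ring B (carvone) → dioxolanone (temporary) → butyrolactone → spiro-tetrahydrofuran → oxirane → 19,6-lactone → ring A.

Key step: step 20

Remark: labdane numbering is used for all intermediates (ring B = C5–C10); α is the face of H-5, β the face of the C10 methyl group; TBS = tert-butyldimethylsilyl.

**Route**

Step 1
Reactants: 1 (R)-(−)-carvone
Product: 3 6-methylcarvone (both C10 epimers), via lithium dienolate 2 (not isolated)
Conditions: LiN(i-Pr)2, THF, −78 °C; MeI, −78 → 0 °C
Reagents that add atoms: iodomethane CI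
Why: Kinetic deprotonation at the α'-methylene group gives the cross-conjugated enolate, and its C-methylation (enolate alkylation) brings in C20; the new stereocentre is erased again in step 2, so the epimer mixture is used as such.

Step 2
Reactants: 3 6-methylcarvone
Product: 5 6-allyl-6-methylcarvone (allyl trans to isopropenyl), via lithium enolate 4 (not isolated)
Conditions: LiN(i-Pr)2, THF, −78 °C; DMPU; allyl bromide, −78 → −20 °C
Reagents that add atoms: allyl bromide C=CCBr
Why: The second enolate alkylation should take place on the face anti to the neighbouring isopropenyl group, which sets the quaternary C10 with the allyl arm (C1 to C3) α and the methyl group β.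

Step 3
Reactants: 5 6-allyl-6-methylcarvone
Product: 8 6α-hydroxy enone, via lithium γ-dienolate 6 (not isolated), via silyl dienol ether 7 (not isolated)
Conditions: LiN(SiMe3)2, THF, −78 °C; Me3SiCl; then mCPBA, NaHCO3, CH2Cl2, −40 °C; aq. citric acid
Reagents that add atoms: 3-chloroperbenzoic acid OOC(=O)c1cccc(Cl)c1
Why: With no α'-hydrogen left the base removes a γ-hydrogen at C6, and peracid oxidation of the derived silyl dienol ether at its terminal C6=C7 bond (vinylogous Rubottom oxidation) from the α-face, anti to the pseudo-axial C10 methyl group, should give the 6α-alcohol.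

Step 4
Reactants: 8 6α-hydroxy enone
Product: 9 6α,19-dihydroxy enone
Conditions: SeO2 (cat.), t-BuOOH, CH2Cl2, 0 °C → rt
Reagents that add atoms: tert-butyl hydroperoxide CC(C)(C)OO
Why: Selenium dioxide allylic oxidation (ene reaction then 2,3-shift) should attack the most electron-rich alkene, the isopropenyl group, at its methyl group and so oxidises C19; no stereocentre is formed.

Step 5
Reactants: 9 6α,19-dihydroxy enone
Product: 10 6α,19-bis(TBS) ether
Conditions: t-BuMe2SiCl, imidazole, DMF, rt
Reagents that add atoms: tert-butyldimethylsilyl chloride CC(C)(C)[Si](C)(C)Cl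
Why: Silylation of both hydroxyl groups (silyl ether protection) shields them from the organometallic and enolate chemistry of steps 6 to 10.

Step 6
Reactants: 10 6α,19-bis(TBS) ether
Product: 11 C9 tertiary vinyl carbinol (both C9 epimers)
Conditions: CH2=CHMgBr, CeCl3, THF, −78 → 0 °C; aq. NH4Cl
Reagents that add atoms: vinylmagnesium bromide C=C[Mg]Br
Why: The organocerium reagent should add 1,2 to the hindered enone carbonyl (Grignard-type addition) and brings in C11 and C12; both C9 epimers are used because C9 becomes trigonal in step 7.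

Step 7
Reactants: 11 C9 tertiary vinyl carbinol
Product: 12 C12 dienyl bromide (C7=C8 and C9=C11)
Conditions: PBr3, pyridine, Et2O, −20 → 0 °C
Reagents that add atoms: phosphorus tribromide BrP(Br)Br
Why: Ionisation of the doubly allylic tertiary alcohol and capture of bromide at the primary terminus (allylic transposition of the SN1-prime type) should give the conjugated dienyl bromide; no stereocentre is formed.

Step 8
Reactants: 13 (R)-malic acid
Product: 14 (2R,4R)-2-tert-butyl-5-oxo-1,3-dioxolane-4-acetic acid
Conditions: t-BuCHO, TsOH (cat.), H2SO4 (cat.), pentane, reflux (water separator)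
Reagents that add atoms: pivalaldehyde CC(C)(C)C=O
Why: Acid-catalysed acetalisation under water removal gives the thermodynamically preferred cis-dioxolanone, whose acetal centre stores the configuration of C13 (self-regeneration of stereocentres).

Step 9
Reactants: 12 C12 dienyl bromide; 14 (2R,4R)-2-tert-butyl-5-oxo-1,3-dioxolane-4-acetic acid
Product: 16 C13-alkylated dioxolanone acid, via dilithium salt 15 (not isolated)
Conditions: 14, LiN(SiMe3)2 (2.1 equiv), THF, −78 °C; then 12, DMPU, −78 → −30 °C; aq. KHSO4
Reagents that add atoms: none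
Why: Alkylation of the dioxolanone enolate should occur anti to the tert-butyl group, so the dienyl chain takes the place of the former hydrogen and quaternary C13 is set with overall retention.

Step 10
Reactants: 16 C13-alkylated dioxolanone acid
Product: 18 C15 hydroxy dioxolanone, via mixed anhydride 17 (not isolated)
Conditions: i-BuOCOCl, N-methylmorpholine, THF, −15 °C; then NaBH4, H2O, −15 → 0 °C
Reagents that add atoms: none
Why: The acid is activated as the mixed carbonic anhydride and reduced by borohydride (mixed-anhydride reduction) faster than the dioxolanone, which unmasks the C15 alcohol without touching the alkenes.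

Step 11
Reactants: 18 C15 hydroxy dioxolanone
Product: 20 9α,13-spiro ether 16,15-olide, via hydroxy lactone 19 (not isolated)
Conditions: camphorsulfonic acid (20 mol%), CH2Cl2, 0 °C → rt
Reagents that add atoms: none
Why: Acid first transfers the acyl group from the acetal oxygen to the C15 hydroxyl (translactonisation, releasing pivalaldehyde) and then protonates the diene at C11, and the tertiary C13 hydroxyl captures the allyl cation at C9 by axial attack on the α-face, anti to the axial C10 methyl group (acid-catalysed dienyl alcohol spiro-etherification), which sets C9.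

Step 12
Reactants: 20 9α,13-spiro ether 16,15-olide
Product: 21 C17 allylic alcohol
Conditions: SeO2 (cat.), t-BuOOH, CH2Cl2, 0 °C → rt
Reagents that add atoms: tert-butyl hydroperoxide CC(C)(C)OO
Why: Selenium dioxide allylic oxidation should occur at the methyl group on the more substituted end of the only trisubstituted alkene (C9 carries no hydrogen), giving the C17 allylic alcohol without a new stereocentre.

Step 13
Reactants: 21 C17 allylic alcohol
Product: 22 7α-bromo-8β,17-diol
Conditions: NBS, THF/H2O, 0 °C
Reagents that add atoms: N-bromosuccinimide O=C1CCC(=O)N1Br; water O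
Why: Bromohydrin formation on the most electron-rich alkene: the bromonium ion should form on the α-face and water opens it at tertiary C8 in the trans-diaxial sense, which sets C8 (β-OH) and C7 (α-Br).

Step 14
Reactants: 22 7α-bromo-8β,17-diol
Product: 23 8β,17-diol
Conditions: Bu3SnH, AIBN (cat.), toluene, 80 °C
Reagents that add atoms: none
Why: Radical chain dehalogenation with tin hydride removes the C7 bromine; the secondary radical has no fast cyclisation or fragmentation pathway, and C8 is untouched.

Step 15
Reactants: 23 8β,17-diol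
Product: 25 8β,17-oxirane bis(TBS) ether, via primary tosylate 24 (not isolated)
Conditions: NaH (2.2 equiv), N-tosylimidazole, THF, 0 °C → rt
Reagents that add atoms: none
Why: The primary alkoxide is sulfonylated selectively and the tertiary C8 alkoxide displaces the tosylate (3-exo-tet Williamson closure), so the oxirane forms with retention at C8 (oxygen β, C17 α).

Step 16
Reactants: 25 8β,17-oxirane bis(TBS) ether
Product: 26 6α,19-diol
Conditions: Bu4NF, THF, 0 °C → rt
Reagents that add atoms: none
Why: Fluoride cleaves both silyl ethers (desilylation) and should leave the oxirane and the lactone intact.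

Step 17
Reactants: 26 6α,19-diol
Product: 27 6-oxo-19-al
Conditions: Dess–Martin periodinane, NaHCO3, CH2Cl2, 0 °C → rt
Reagents that add atoms: none
Why: Dess–Martin oxidation converts the secondary C6 alcohol and the allylic C19 alcohol into the ketone and the enal under buffered, non-basic conditions that should preserve C5 and the β-epoxy ketone.

Step 18
Reactants: 27 6-oxo-19-al
Product: 28 6β,19-diol
Conditions: NaBH4, CeCl3·7H2O, MeOH, −78 °C
Reagents that add atoms: none
Why: In the Luche reduction hydride adds 1,2 to the enal and should attack the C6 ketone from the α-face, because the axial β-trajectory is blocked by the syn-axial C10 methyl group and C8 oxirane oxygen, which sets C6 (β-OH) cis to the C5 side chain.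

Step 19
Reactants: 28 6β,19-diol
Product: 31 8β,17:9α,13-diepoxy-3,4-secolabda-2,4(18)-diene-19,6β:16,15-diolide, via hydroxy enal 29 (not isolated), via lactol 30 (not isolated)
Conditions: MnO2 (excess), CH2Cl2, rt
Reagents that add atoms: none
Why: MnO2 oxidises only the allylic primary alcohol; the enal is trapped by the cis 6β-hydroxyl as the lactol, which is oxidised on to the α-methylene-γ-butyrolactone (oxidative lactonisation), leaving no new stereocentre.

Step 20
Reactants: 31 8β,17:9α,13-diepoxy-3,4-secolabda-2,4(18)-diene-19,6β:16,15-diolide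
Product: 32 (13R)-8β,17:9α,13-diepoxylabdane-19,6β:16,15-diolide
Conditions: Mn(dpm)3 (dpm = dipivaloylmethanate, 10 mol%), PhSiH3 (slow addition), t-BuOOH, i-PrOH, 0.005 M, rt
Reagents that add atoms: none
Why: Proposed new method: hydrogen-atom transfer from a manganese hydride (formed from Mn(dpm)3, PhSiH3 and t-BuOOH) to the terminal carbon C18 of the α-methylene lactone should give the tertiary α-acyl radical at C4, which adds to the terminal carbon C3 of the C10 allyl arm, and the secondary C2 radical is quenched by a second hydrogen-atom transfer, so ring A, the C3–C4 bond, the C18 methyl group and the quaternary C4 arise in one operation. The closest known reaction types are the Mukaiyama-type hydrogen-atom-transfer hydrofunctionalisation of α,β-unsaturated esters, hydrogen-atom-transfer-initiated Giese-type cyclisations of dienes and atom-transfer 6-endo cyclisations of α-carbonyl radicals. Ring A closes in the 6-endo-trig mode through a chair transition state, because the C4 and C1 arms are trans-diequatorial on ring B, whereas 5-exo closure would build a strained trans-fused hydrindane onto the lactone. The only new stereocentre, C4, is controlled by the cis-fused 19,6β-lactone: C19 is tied to O6 on the β-face, so C3 can bond only on the face syn to C10 and the new methyl group is forced α. The step needs hydrogen-atom transfer to the conjugated 1,1-disubstituted alkene in preference to the monosubstituted allyl group, and cyclisation before reduction of the C4 radical; the first should be secured by the stability of the tertiary α-acyl radical, the second by high dilution and slow silane addition, and the neutral conditions should leave the oxirane and both lactones untouched.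

**Compound list**

1 | (R)-(−)-carvone | CC1=CC[C@H](CC1=O)C(C)=C | starting material
2 | lithium dienolate of carvone (C10 deprotonated) | [Li+].[O-]C1=C[C@H](C(C)=C)CC=C1C | intermediate
3 | 6-methylcarvone (both C10 epimers) | O=C1C(C)=CC[C@@H](C(C)=C)C1C | intermediate
4 | lithium enolate of 6-methylcarvone | [Li+].[O-]C1=C(C)[C@H](C(C)=C)CC=C1C | intermediate
5 | 6-allyl-6-methylcarvone (C10: methyl β and cis to isopropenyl; allyl α) | O=C1C(C)=CC[C@@H](C(C)=C)[C@]1(C)CC=C | intermediate
6 | lithium γ-dienolate of 5 (C6 deprotonated) | [Li+].[O-]C1=C(C)C=C[C@@H](C(C)=C)[C@]1(C)CC=C | intermediate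
7 | trimethylsilyl dienol ether of 5 (C8=C9 and C6=C7) | C[Si](C)(C)OC1=C(C)C=C[C@@H](C(C)=C)[C@]1(C)CC=C | intermediate
8 | 6α-hydroxy enone (OH at C6 trans to isopropenyl) | O=C1C(C)=C[C@H](O)[C@@H](C(C)=C)[C@]1(C)CC=C | intermediate
9 | 6α,19-dihydroxy enone (isopropenyl methyl oxidised to CH2OH) | O=C1C(C)=C[C@H](O)[C@@H](C(=C)CO)[C@]1(C)CC=C | intermediate
10 | 6α,19-bis(TBS) ether of 9 | O=C1C(C)=C[C@H](O[Si](C)(C)C(C)(C)C)[C@@H](C(=C)CO[Si](C)(C)C(C)(C)C)[C@]1(C)CC=C | intermediate
11 | C9 tertiary vinyl carbinol (both C9 epimers) | C=CC1(O)C(C)=C[C@H](O[Si](C)(C)C(C)(C)C)[C@@H](C(=C)CO[Si](C)(C)C(C)(C)C)[C@]1(C)CC=C | intermediate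
12 | 12-bromo-6α,19-bis(TBSO)-3,4-seco-13,14,15,16-tetranorlabda-2,4(18),7,9(11)-tetraene | BrCC=C1C(C)=C[C@H](O[Si](C)(C)C(C)(C)C)[C@@H](C(=C)CO[Si](C)(C)C(C)(C)C)[C@]1(C)CC=C | intermediate
13 | (R)-malic acid | O[C@H](CC(=O)O)C(=O)O | starting material
14 | (2R,4R)-2-tert-butyl-5-oxo-1,3-dioxolane-4-acetic acid (cis) | OC(=O)C[C@H]1O[C@@H](C(C)(C)C)OC1=O | intermediate
15 | dilithium enolate carboxylate of 14 | [Li+].[Li+].[O-]C(=O)CC1=C([O-])O[C@H](C(C)(C)C)O1 | intermediate
16 | C13-alkylated dioxolanone acid (dienyl chain anti to tert-butyl) | OC(=O)C[C@@]1(CC=C2C(C)=C[C@H](O[Si](C)(C)C(C)(C)C)[C@@H](C(=C)CO[Si](C)(C)C(C)(C)C)[C@]2(C)CC=C)O[C@@H](C(C)(C)C)OC1=O | intermediate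
17 | isobutyl carbonic mixed anhydride of 16 | CC(C)COC(=O)OC(=O)C[C@@]1(CC=C2C(C)=C[C@H](O[Si](C)(C)C(C)(C)C)[C@@H](C(=C)CO[Si](C)(C)C(C)(C)C)[C@]2(C)CC=C)O[C@@H](C(C)(C)C)OC1=O | intermediate
18 | C15 hydroxy dioxolanone | OCC[C@@]1(CC=C2C(C)=C[C@H](O[Si](C)(C)C(C)(C)C)[C@@H](C(=C)CO[Si](C)(C)C(C)(C)C)[C@]2(C)CC=C)O[C@@H](C(C)(C)C)OC1=O | intermediate
19 | (13R)-6α,19-bis(TBSO)-13-hydroxy-3,4-secolabda-2,4(18),7,9(11)-tetraen-16,15-olide | O[C@]1(CC=C2C(C)=C[C@H](O[Si](C)(C)C(C)(C)C)[C@@H](C(=C)CO[Si](C)(C)C(C)(C)C)[C@]2(C)CC=C)CCOC1=O | intermediate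
20 | (13R)-6α,19-bis(TBSO)-9α,13-epoxy-3,4-secolabda-2,4(18),7-trien-16,15-olide | CC1=C[C@H](O[Si](C)(C)C(C)(C)C)[C@@H](C(=C)CO[Si](C)(C)C(C)(C)C)[C@](C)(CC=C)[C@@]13CC[C@]2(CCOC2=O)O3 | intermediate
21 | 17-hydroxy derivative of 20 | OCC1=C[C@H](O[Si](C)(C)C(C)(C)C)[C@@H](C(=C)CO[Si](C)(C)C(C)(C)C)[C@](C)(CC=C)[C@@]13CC[C@]2(CCOC2=O)O3 | intermediate
22 | 7α-bromo-8β,17-dihydroxy-6α,19-bis(TBSO)-9α,13-epoxy-3,4-secolabda-2,4(18)-dien-16,15-olide | OC[C@]1(O)[C@H](Br)[C@H](O[Si](C)(C)C(C)(C)C)[C@@H](C(=C)CO[Si](C)(C)C(C)(C)C)[C@](C)(CC=C)[C@@]13CC[C@]2(CCOC2=O)O3 | intermediate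
23 | 8β,17-dihydroxy-6α,19-bis(TBSO)-9α,13-epoxy-3,4-secolabda-2,4(18)-dien-16,15-olide | OC[C@]1(O)C[C@H](O[Si](C)(C)C(C)(C)C)[C@@H](C(=C)CO[Si](C)(C)C(C)(C)C)[C@](C)(CC=C)[C@@]13CC[C@]2(CCOC2=O)O3 | intermediate
24 | 17-O-tosylate of 23 | Cc1ccc(cc1)S(=O)(=O)OC[C@]1(O)C[C@H](O[Si](C)(C)C(C)(C)C)[C@@H](C(=C)CO[Si](C)(C)C(C)(C)C)[C@](C)(CC=C)[C@@]13CC[C@]2(CCOC2=O)O3 | intermediate
25 | 6α,19-bis(TBSO)-8β,17:9α,13-diepoxy-3,4-secolabda-2,4(18)-dien-16,15-olide | C=CC[C@@]1(C)[C@H](C(=C)CO[Si](C)(C)C(C)(C)C)[C@@H](O[Si](C)(C)C(C)(C)C)C[C@@]2(CO2)[C@]13CC[C@]4(CCOC4=O)O3 | intermediate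
26 | 6α,19-dihydroxy-8β,17:9α,13-diepoxy-3,4-secolabda-2,4(18)-dien-16,15-olide | C=CC[C@@]1(C)[C@H](C(=C)CO)[C@@H](O)C[C@@]2(CO2)[C@]13CC[C@]4(CCOC4=O)O3 | intermediate
27 | 6-oxo-19-al (8β,17:9α,13-diepoxy-6,19-dioxo-3,4-secolabda-2,4(18)-dien-16,15-olide) | C=CC[C@@]1(C)[C@H](C(=C)C=O)C(=O)C[C@@]2(CO2)[C@]13CC[C@]4(CCOC4=O)O3 | intermediate
28 | 6β,19-dihydroxy-8β,17:9α,13-diepoxy-3,4-secolabda-2,4(18)-dien-16,15-olide | C=CC[C@@]1(C)[C@H](C(=C)CO)[C@H](O)C[C@@]2(CO2)[C@]13CC[C@]4(CCOC4=O)O3 | intermediate
29 | 6β-hydroxy-19-al | C=CC[C@@]1(C)[C@H](C(=C)C=O)[C@H](O)C[C@@]2(CO2)[C@]13CC[C@]4(CCOC4=O)O3 | intermediate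
30 | 19,6β-lactol (both C19 epimers) | C=CC[C@@]1(C)[C@@H]5C(=C)C(O)O[C@@H]5C[C@@]2(CO2)[C@]13CC[C@]4(CCOC4=O)O3 | intermediate
31 | (13R)-8β,17:9α,13-diepoxy-3,4-secolabda-2,4(18)-diene-19,6β:16,15-diolide | C=CC[C@@]1(C)[C@@H]5C(=C)C(=O)O[C@@H]5C[C@@]2(CO2)[C@]13CC[C@]4(CCOC4=O)O3 | intermediate
32 | (13R)-8β,17:9α,13-diepoxylabdane-19,6β:16,15-diolide (CNP0105047.2) | C[C@@]12CCC[C@]3(C)C(=O)O[C@H](C[C@@]4(CO4)[C@]14CC[C@]1(CCOC1=O)O4)[C@H]23 | target

**Step count and risks**

Total step count: 20. Longest linear sequence: 19 steps (steps 1–7 and 9–20, from (R)-carvone); step 8 prepares the malic acid fragment.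

Steps most likely to fail:

1. Step 20 (proposed new method). The C4 radical may be reduced before it cyclises, hydrogen-atom transfer may go to the allyl group (leading to a constitutional isomer), or closure may go 5-exo. The fallback is a polar ring closure by known chemistry; it sets out from 31 and comes back at 32. Conjugate reduction of the α-methylene lactone with [(Ph3P)CuH]6 (benzene, rt) should give the 4-methyl lactone, the dihydro lactone F1 (both C4 epimers). Hydroboration of the allyl group with 9-BBN followed by NaBO3 should give the primary alcohol F2, and TsCl in pyridine the tosylate F3. Treatment with KN(SiMe3)2 (THF, −78 → 0 °C) generates the lactone enolate at C4, the only enolisable position, and 6-exo-tet alkylation closes ring A; the C4 configuration is again dictated by the cis-fused lactone, so both epimers of F3 should converge on 32.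

2. Step 13. Chemoselectivity between the three alkenes may be lost, or the bromonium ion may open at the wrong carbon or face. The fallback delivers the C8 oxygen intramolecularly; it sets out from 21 and comes back at 23. The allylic alcohol is converted with Boc2O and DMAP into the tert-butyl carbonate F4. Iodine (MeCN, −20 °C) should then give the iodo carbonate F5 by 5-exo attack of the carbonate carbonyl oxygen on C8, anti to the α-iodonium ion, with loss of isobutene (iodocarbonate cyclisation). Bu3SnH with AIBN removes the iodine to give the cyclic carbonate F6, and K2CO3 in MeOH at 0 °C releases the 8β,17-diol 23.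

3. Step 11. The dienyl cation may be diverted (proton loss to a triene, or closure on the wrong face of C9) and the acid may strip the silyl ethers. The fallback separates the two events and replaces the proton by a selenium electrophile; it sets out from 18 and comes back at 20. Et3N in CH2Cl2 should induce the translactonisation and give the hydroxy lactone 19, which is isolated. N-(Phenylseleno)phthalimide with catalytic camphorsulfonic acid (CH2Cl2, −78 °C) should then effect selenoetherification, selenium adding at C11 and the C13 hydroxyl at C9, to give the C11 selenide F7. Bu3SnH with AIBN (toluene, 80 °C) removes the selenium and gives 20.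

**Further compounds**

F1 | step 20 | dihydro lactone: 3,4-secolabd-2-ene analogue of 31 with C4–H and C18 methyl (both C4 epimers) | C=CC[C@@]1(C)[C@@H]5C(C)C(=O)O[C@@H]5C[C@@]2(CO2)[C@]13CC[C@]4(CCOC4=O)O3
F2 | step 20 | primary alcohol: 3-hydroxy-3,4-seco derivative of F1 | OCCC[C@@]1(C)[C@@H]5C(C)C(=O)O[C@@H]5C[C@@]2(CO2)[C@]13CC[C@]4(CCOC4=O)O3
F3 | step 20 | tosylate of F2 | Cc1ccc(cc1)S(=O)(=O)OCCC[C@@]1(C)[C@@H]5C(C)C(=O)O[C@@H]5C[C@@]2(CO2)[C@]13CC[C@]4(CCOC4=O)O3
F4 | step 13 | tert-butyl carbonate of 21 (at O17) | CC(C)(C)OC(=O)OCC1=C[C@H](O[Si](C)(C)C(C)(C)C)[C@@H](C(=C)CO[Si](C)(C)C(C)(C)C)[C@](C)(CC=C)[C@@]13CC[C@]2(CCOC2=O)O3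
F5 | step 13 | iodo carbonate: 7α-iodo-8β,17-cyclic carbonate | O=C5OC[C@]1(O5)[C@H](I)[C@H](O[Si](C)(C)C(C)(C)C)[C@@H](C(=C)CO[Si](C)(C)C(C)(C)C)[C@](C)(CC=C)[C@@]13CC[C@]2(CCOC2=O)O3
F6 | step 13 | cyclic carbonate of 23 (8β,17-carbonate) | O=C5OC[C@]1(O5)C[C@H](O[Si](C)(C)C(C)(C)C)[C@@H](C(=C)CO[Si](C)(C)C(C)(C)C)[C@](C)(CC=C)[C@@]13CC[C@]2(CCOC2=O)O3
F7 | step 11 | C11 selenide: 11-phenylselanyl derivative of 20 (both C11 epimers) | CC1=C[C@H](O[Si](C)(C)C(C)(C)C)[C@@H](C(=C)CO[Si](C)(C)C(C)(C)C)[C@](C)(CC=C)[C@@]13C([Se]c5ccccc5)C[C@]2(CCOC2=O)O3
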